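Remark on the chemistry: ring A is numbered as in the target phenol throughout (C1 oxygen or its nitrogen surrogate, C6 ether oxygen), ring B positions carry primes, and compound names use their own locants. The target has no stereocentre, so no descriptors are needed.

## Structural features

The target 9 is an achiral diaryl ether in which one oxygen joins C6 of ring A to C1' of ring B. Ring A is pentasubstituted, with the hydroxyl on C1, the ether oxygen on C6 and three contiguous bromines on C3, C4 and C5, so C2 carries its only hydrogen. Ring B is a 2',4'-dibromophenyl group. The five aryl–bromine bonds are the fragile part, since they exclude catalytic hydrogenation, zerovalent palladium or nickel chemistry and unselective halogen–metal exchange, and the free phenol is easily oxidised and over-brominated. The real difficulty is regiochemical, because an oxygen on C1 sends electrophiles to C2 and C4, yet C2 must stay free while C3 and C5, both meta to C1, must be brominated. The key step uses the fact that C3 and C5 are the two ortho positions of C4, are para and ortho to the C6 ether oxygen, and are meta to C1. With a temporary amino group on C4 and a nitro group on C1, all three substituents point to C3 and C5 and the nitro group deactivates C2; afterwards the amine becomes the C4 bromine and the nitro group becomes the C1 hydroxyl.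

## Logic of the disconnections

**9 ⇒ 7 (through 8).** The C1–O bond is cut and a C1–N bond takes its place. An oxygen on C1 would direct to C2 and C4, whereas nitrogen on C1 can be carried as a nitro group that does the opposite. The gain is that the most activating and most oxidisable group appears only in the last step. The forward step must turn a weakly basic, ortho-aryloxy amine into a hydroxyl without letting the reactive C1 intermediate attack ring B.

**7 ⇒ 6.** No skeletal bond is cut; the N–H bonds are exchanged for N–O bonds. The nitro group of 6 is inert to the diazonium chemistry that sets C4–Br, and earlier it is the meta director and the activator for ether formation. The forward reduction must leave five C–Br bonds and the ether untouched.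

**6 ⇒ 4 (through 5).** The C4–Br bond is cut and replaced by C4–N. This removes the central bromine, which no director could place selectively, and uncovers the amine that controls both neighbouring carbons. The forward step must diazotise an amine flanked by two bromines and para to a nitro group, and replace it by bromide.

**4 ⇒ 3.** The C3–Br and C5–Br bonds are cut together. In 3 three substituents agree on these two carbons, so two bromines are removed in one operation and a simple trisubstituted ring A remains. The forward step must brominate ring A twice, once at a hindered site, and leave C2 and ring B alone.

**3 ⇒ 1 + 2.** The C6–O bond on the ring A side of the ether is cut. This gives two commercial fragments: 2 holds ring B with both bromines, and 1 holds ring A with a leaving group ortho to the nitro group. The forward step needs a hindered, weakly basic phenoxide to displace fluoride while the free amino group stays out of the reaction.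

## Other disconnections considered

Alternative 1: The cut runs through the O–C1' bond of the ether and the C2'–Br bond of ring B at once. In the forward key step the phenoxide of 2,3,4-tribromo-6-methoxyphenol A2 would add to the aryne released by a fluoride source from 2-(trimethylsilyl)phenyl trifluoromethanesulfonate A3. The resulting ortho aryl anion would take bromine from 1,2-dibromo-1,1,2,2-tetrachloroethane A4 to give 1,2,3-tribromo-4-(2-bromophenoxy)-5-methoxybenzene A1. In its favour, the coupling is convergent and mild, the symmetric aryne raises no regiochemical question, and a hindered phenoxide should add to an aryne more readily than it would couple in a copper-mediated ether synthesis. A2 should be a simple bromination product, since its bromines lie ortho and para to the free hydroxyl and para to the methoxy group. Against it, A1 still lacks the C4' bromine, so a later electrophilic bromination of A1 must choose C4' of ring B over C2 of ring A, which is ortho to a methoxy group. The aryl anion may also be quenched by a proton before it meets A4, and A4 may brominate the phenoxide of A2 directly. On structure the alternative is the better plan in one respect, because the C1 oxygen is present from the start as a methyl ether and no diazonium ion ever sits beside the ether oxygen. On step economy it is at least the equal (bromination to A2, aryne coupling to A1, ring B bromination, O-demethylation: four steps against five). On mechanism it is weaker: the three-component capture and the late ring-selective bromination are less predictable than the triply reinforced bromination of 3, and A3 is a much costlier source of ring B than 2.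

Alternative 2: Ring A itself is dissected at C2–C3 and C5–C6, leaving a three-carbon nitro ketone and a three-carbon dialdehyde. In the forward key step 1-(2,4-dibromophenoxy)-3-nitropropan-2-one A6 would condense through both α-carbons with the two formyl groups of bromomalonaldehyde A7 and aromatise by loss of water to 4-bromo-2-(2,4-dibromophenoxy)-6-nitrophenol A5. In its favour, A5 would hold the hydroxyl, the ether and the C4 bromine of ring A after a single ring-forming step, and ring B would come intact from 2. The nitro group of A5 sits on C2 of ring A and could then be reduced to 2-amino-4-bromo-6-(2,4-dibromophenoxy)phenol A8, whose amino group is ortho to C3 and para to C5 and would steer the two missing bromines there before reductive deamination. Against it, A6 is an α-nitro ketone with an aryloxy group on the other α-carbon. It is prone to base-induced cleavage, and its two α-positions differ greatly in acidity, so the second closure through the aryloxy-bearing carbon on the way to A5 is uncertain. A7 is a sensitive, largely enolised dialdehyde and a poor electrophile as its anion. A8 is an air-sensitive ortho-aminophenol that bromine can oxidise, and its deamination would be complicated by the neighbouring hydroxyl (cyclic diazo-oxide formation). In directing logic the two plans are equals, since both use a temporary nitrogen substituent to override the oxygen directors. The alternative is the better one in that the C1 hydroxyl never has to be made from a diazonium ion next to the ether oxygen. On mechanism it rests on a condensation whose precedent concerns simpler ketones and a nitro-substituted dialdehyde, whereas the chosen key step is a standard aromatic substitution. On step economy it is longer: preparing A6, ring closure to A5, reduction to A8, dibromination and deamination add up to about seven steps.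

Alternative 3: Ring B is dissected at C1'–C2' and C5'–C6'. In the forward key step 1,2,3-tribromo-4-(ethynyloxy)-5-methoxybenzene A10, the ethynyl ether of A2, would undergo a [4+2] cycloaddition across C3 and C6 of 3,5-dibromo-2H-pyran-2-one A11. Decarboxylative cycloreversion of the bridged adduct would close aromatic ring B and give 1,2,3-tribromo-4-(2,4-dibromophenoxy)-5-methoxybenzene A9. In its favour, both ring B bromines arrive from A11 in fixed positions. The polarity matches: the nucleophilic terminal carbon of A10 should bond to C6 of A11 and the oxygen-bearing carbon to C3, which gives the 2',4' pattern. A9 is the methyl ether of 9, so after the key step only O-demethylation of A9 remains. Against it, A10 would normally be made by O-dichlorovinylation of A2 and elimination with an alkyllithium, which three aryl bromides are unlikely to tolerate because of halogen–lithium exchange. Aryl ynol ethers such as A10 are prone to hydration and thermal decomposition, and pyrone–alkyne cycloadditions usually need high temperatures. The effort also goes into building ring B, which is bought complete as 2. On step count it is the equal of the chosen plan (bromination to A2, vinyl ether, A10, cycloaddition to A9, demethylation: five steps). On structure it is better in that no diazonium chemistry is needed and the C1 oxygen is present throughout. On mechanism the regiochemistry of A9 rests on the polarisation of a pericyclic reaction, which is credible, but the preparation and handling of A10 are a weaker foundation than the substitution chemistry of the chosen route.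

Key step: step 2

## Route

Step 1
Reactants: 1 3-fluoro-4-nitroaniline; 2 2,4-dibromophenol
Product: 3 3-(2,4-dibromophenoxy)-4-nitroaniline
Conditions: K2CO3 (1.5 equiv), DMF, 90 °C
Reagents that add atoms: none
Why: Nucleophilic aromatic substitution by addition–elimination through a Meisenheimer complex: the fluorine of 1 is ortho to the nitro group and should be displaced by the phenoxide of 2, while the para-nitroaniline nitrogen is too weakly nucleophilic to compete and the bromines of 2 are unactivated.

Step 2
Reactants: 3 3-(2,4-dibromophenoxy)-4-nitroaniline
Product: 4 2,6-dibromo-3-(2,4-dibromophenoxy)-4-nitroaniline
Conditions: Br2 (2.2 equiv), AcOH, 20 → 50 °C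
Reagents that add atoms: bromine, BrBr
Why: Electrophilic aromatic substitution: Br2 attacks ring A of 3 to give Wheland intermediates whose positive charge is delocalised onto the C4 amino nitrogen, and loss of a proton restores the arene, once at C3 and once at C5 (target numbering). The closest known reaction type is the ortho,ortho-dibromination of 4-nitroanilines with bromine in acetic acid. No ring is closed and no stereocentre is formed; two C–Br bonds are made. The step needs site selectivity between C3 and C5 on one hand and C2 and the free C6' of ring B on the other. The amino group (ortho), the C6 aryloxy group (para to C3, ortho to C5) and the C1 nitro group (meta) all point to C3 and C5, whereas C2 is ortho to the nitro group and meta to both donors. Ring B carries two bromines and its oxygen is shared with the nitro-substituted ring A, so C6' should not compete with an aniline ring. The first bromine should enter at the unhindered C3 and the second at C5, between the amine and the ether, which is why gentle warming and a slight excess of bromine are planned. After two substitutions no activated position remains, which limits over-bromination.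

Step 3
Reactants: 4 2,6-dibromo-3-(2,4-dibromophenoxy)-4-nitroaniline
Product: 6 1,2,3-tribromo-4-(2,4-dibromophenoxy)-5-nitrobenzene, via arenediazonium hydrogen sulfate 5 (not isolated)
Conditions: NaNO2 (1.05 equiv), conc. H2SO4, AcOH, 0–15 °C; then CuBr (0.5 equiv), 48% aq. HBr, 0 → 60 °C
Reagents that add atoms: hydrobromic acid, Br (bromide passed to carbon by CuBr); sodium nitrite, [Na+].[O-]N=O (second nitrogen of 5 only); sulfuric acid, OS(=O)(=O)O (counter-ion of 5 only)
Why: Sandmeyer reaction: the very weakly basic amine is diazotised with nitrosylsulfuric acid, monovalent copper reduces the diazonium ion to the C4 aryl radical with loss of N2, and the radical takes bromine from divalent copper bromide; the radical is meta to the aryloxy group and so has no cyclisation path. Bromide is the only halide in the medium, so any exchange at the activated ortho bromines of 5 is degenerate.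

Step 4
Reactants: 6 1,2,3-tribromo-4-(2,4-dibromophenoxy)-5-nitrobenzene
Product: 7 3,4,5-tribromo-2-(2,4-dibromophenoxy)aniline
Conditions: Fe powder (5 equiv), AcOH, EtOH, H2O, 70 °C
Reagents that add atoms: none
Why: Béchamp-type dissolving-metal reduction of the nitro group through the nitroso and hydroxylamine stages; iron in acetic acid should leave aryl bromides and the diaryl ether intact, unlike catalytic hydrogenation.

Step 5
Reactants: 7 3,4,5-tribromo-2-(2,4-dibromophenoxy)aniline
Product: 9 3,4,5-tribromo-2-(2,4-dibromophenoxy)phenol, via arenediazonium hydrogen sulfate 8 (not isolated)
Conditions: NaNO2 (1.05 equiv), conc. H2SO4, AcOH, 0–10 °C; then Cu(NO3)2 (50 equiv), Cu2O (0.5 equiv), H2O, 20 °C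
Reagents that add atoms: water, O; sodium nitrite, [Na+].[O-]N=O (second nitrogen of 8 only); sulfuric acid, OS(=O)(=O)O (counter-ion of 8 only)
Why: Diazotisation followed by copper-mediated hydroxy-dediazoniation: monovalent copper reduces the diazonium ion to the C1 aryl radical, which the large excess of hydrated divalent copper captures and converts into the phenol at room temperature; fast capture is meant to outrun attack of the radical on C6' of ring B, and the acidic medium suppresses azo coupling with the product.

## Compound list

1 | 3-fluoro-4-nitroaniline | Nc1ccc([N+](=O)[O-])c(F)c1 | starting material
2 | 2,4-dibromophenol | Oc1ccc(Br)cc1Br | starting material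
3 | 3-(2,4-dibromophenoxy)-4-nitroaniline | Nc1ccc([N+](=O)[O-])c(Oc2ccc(Br)cc2Br)c1 | intermediate
4 | 2,6-dibromo-3-(2,4-dibromophenoxy)-4-nitroaniline | Nc1c(Br)cc([N+](=O)[O-])c(Oc2ccc(Br)cc2Br)c1Br | intermediate
5 | 2,6-dibromo-3-(2,4-dibromophenoxy)-4-nitrobenzenediazonium hydrogen sulfate | N#[N+]c1c(Br)cc([N+](=O)[O-])c(Oc2ccc(Br)cc2Br)c1Br.OS(=O)(=O)[O-] | intermediate
6 | 1,2,3-tribromo-4-(2,4-dibromophenoxy)-5-nitrobenzene | [O-][N+](=O)c1cc(Br)c(Br)c(Br)c1Oc1ccc(Br)cc1Br | intermediate
7 | 3,4,5-tribromo-2-(2,4-dibromophenoxy)aniline | Nc1cc(Br)c(Br)c(Br)c1Oc1ccc(Br)cc1Br | intermediate
8 | 3,4,5-tribromo-2-(2,4-dibromophenoxy)benzenediazonium hydrogen sulfate | N#[N+]c1cc(Br)c(Br)c(Br)c1Oc1ccc(Br)cc1Br.OS(=O)(=O)[O-] | intermediate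
9 | 3,4,5-tribromo-2-(2,4-dibromophenoxy)phenol | Oc1cc(Br)c(Br)c(Br)c1Oc1ccc(Br)cc1Br | target

## Step count and risk assessment

Total step count: 5. Longest linear sequence: 5 steps (1 → 3 → 4 → 6 → 7 → 9, with 2 entering in step 1).

**Step 2 (key step).** The most likely failure is a stalled second bromination at C5, the carbon wedged between the amino group and the bulky aryloxy group. Forcing it with more bromine or heat could bring oxidative degradation of the amine. The fallback reverses the order of C–Br and C–O bond formation. It sets out from 1, which is dibrominated with Br2 in AcOH; both positions ortho to the amine are then flanked only by hydrogen or by the small fluorine. This gives 2,6-dibromo-3-fluoro-4-nitroaniline F1. Its fluorine, still ortho to the nitro group, is then displaced by the phenoxide of 2 (Cs2CO3, DMSO, 80 °C), and the sequence returns to the route at 4.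

**Step 5.** Three processes threaten it: intramolecular arylation of ring B by the radical or cation generated at C1 (closure to a dibenzofuran), hydrodediazoniation, and azo coupling of unreacted diazonium ion with the phenol as it forms. The fallback replaces oxygen delivery to a C1 radical by a boron oxidation. It sets out from 7, which is diazotised as in step 5, and the solution of 8 is run into aqueous KI at 0–20 °C. Iodine transfer to the aryl radical from iodine and triiodide needs no copper and should be fast enough to outrun cyclisation. This gives 1,2,3-tribromo-4-(2,4-dibromophenoxy)-5-iodobenzene F2. Selective iodine–magnesium exchange (iPrMgCl, THF, −40 °C) should leave the bromides alone at this temperature, and the arylmagnesium species has no ortho halogen to eliminate. Trapping with 2-isopropoxy-4,4,5,5-tetramethyl-1,3,2-dioxaborolane should give 2-[3,4,5-tribromo-2-(2,4-dibromophenoxy)phenyl]-4,4,5,5-tetramethyl-1,3,2-dioxaborolane F3. Oxidation with H2O2 and NaOH in THF and water at 0 °C returns to the route at 9.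

**Step 3.** The amine is very weakly basic and flanked by two bromines, so diazotisation may be incomplete. The strongly electrophilic diazonium ion may also be attacked by water during transfer into aqueous acid, with displacement of an ortho bromine or premature loss of the diazonio group. The fallback leaves the aqueous one-pot protocol and separates the two events. It sets out from 4, which is diazotised with NOBF4 in MeCN at −20 → 0 °C and precipitated with diethyl ether as 2,6-dibromo-3-(2,4-dibromophenoxy)-4-nitrobenzenediazonium tetrafluoroborate F4. The salt is then treated with KBr and catalytic CuBr, CuBr2 and 1,10-phenanthroline in MeCN at 20 °C, returning to the route at 6.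

**Step 1.** The substitution may be slow, because the para-amino group donates into the nitro group and weakens its activation of the C–F bond, and the phenoxide is hindered and weakly nucleophilic. Prolonged heating could then allow N-arylation of the aniline. The fallback introduces the nitrogen last. It sets out from 2, which is combined with commercial 2,4-difluoronitrobenzene ([O-][N+](=O)c1ccc(F)cc1F) under conditions that favour attack ortho to the nitro group (K2CO3, toluene, 60 °C). This should give 2-(2,4-dibromophenoxy)-4-fluoro-1-nitrobenzene F5. The remaining para fluorine is then displaced with aqueous NH3 in DMSO at 90 °C in a sealed vessel, returning to the route at 3.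

## Further compounds

F1 | step 2 | 2,6-dibromo-3-fluoro-4-nitroaniline | Nc1c(Br)cc([N+](=O)[O-])c(F)c1Br
F2 | step 5 | 1,2,3-tribromo-4-(2,4-dibromophenoxy)-5-iodobenzene | Ic1cc(Br)c(Br)c(Br)c1Oc1ccc(Br)cc1Br
F3 | step 5 | 2-[3,4,5-tribromo-2-(2,4-dibromophenoxy)phenyl]-4,4,5,5-tetramethyl-1,3,2-dioxaborolane | CC1(C)OB(OC1(C)C)c1cc(Br)c(Br)c(Br)c1Oc1ccc(Br)cc1Br
F4 | step 3 | 2,6-dibromo-3-(2,4-dibromophenoxy)-4-nitrobenzenediazonium tetrafluoroborate | N#[N+]c1c(Br)cc([N+](=O)[O-])c(Oc2ccc(Br)cc2Br)c1Br.F[B-](F)(F)F
F5 | step 1 | 2-(2,4-dibromophenoxy)-4-fluoro-1-nitrobenzene | [O-][N+](=O)c1ccc(F)cc1Oc1ccc(Br)cc1Br
A1 | alternative 1 | 1,2,3-tribromo-4-(2-bromophenoxy)-5-methoxybenzene | COc1cc(Br)c(Br)c(Br)c1Oc1ccccc1Br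
A2 | alternative 1 | 2,3,4-tribromo-6-methoxyphenol | COc1cc(Br)c(Br)c(Br)c1O
A3 | alternative 1 | 2-(trimethylsilyl)phenyl trifluoromethanesulfonate | C[Si](C)(C)c1ccccc1OS(=O)(=O)C(F)(F)F
A4 | alternative 1 | 1,2-dibromo-1,1,2,2-tetrachloroethane | BrC(Cl)(Cl)C(Cl)(Cl)Br
A5 | alternative 2 | 4-bromo-2-(2,4-dibromophenoxy)-6-nitrophenol | Oc1c(Oc2ccc(Br)cc2Br)cc(Br)cc1[N+](=O)[O-]
A6 | alternative 2 | 1-(2,4-dibromophenoxy)-3-nitropropan-2-one | O=C(COc1ccc(Br)cc1Br)C[N+](=O)[O-]
A7 | alternative 2 | bromomalonaldehyde (2-bromopropanedial) | O=CC(Br)C=O
A8 | alternative 2 | 2-amino-4-bromo-6-(2,4-dibromophenoxy)phenol | Nc1cc(Br)cc(Oc2ccc(Br)cc2Br)c1O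
A9 | alternative 3 | 1,2,3-tribromo-4-(2,4-dibromophenoxy)-5-methoxybenzene | COc1cc(Br)c(Br)c(Br)c1Oc1ccc(Br)cc1Br
A10 | alternative 3 | 1,2,3-tribromo-4-(ethynyloxy)-5-methoxybenzene | COc1cc(Br)c(Br)c(Br)c1OC#C
A11 | alternative 3 | 3,5-dibromo-2H-pyran-2-one | O=C1OC=C(Br)C=C1Br
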